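Both pyranone rings are disconnected at once: in each flavone unit the bonds O1–C8a, C4–C4a and O1–C2 are cut, leaving a biaryl that holds only the two rings A, joined C6–C8''. The feature exploited is that O-5 sits on the carbon next to C4a in both rings A, so each ring A can enter as a 3-alkoxyaryne across C4a–C8a that takes the carboxylate oxygen at C8a and the acyl carbon at C4a. One fluoride-triggered operation with two molecules of an arylpropiolic acid then forms six bonds and both rings C. The precursor is a biaryl bis(2-trimethylsilylaryl triflate), one ring 2,6-dimethoxylated, the other bis(benzyloxy)-substituted.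

Key step: step 10

Assumption: the SMILES fixes no configuration at the hindered C6–C8'' axis and the molecule has no stereocentre, so the biaryl is made without control of axial chirality.
Remark: arynes, aryl anions and palladium species without lifetime are discussed in the Why lines; the numbered in-flask intermediates are the species that persist in solution.

Step 1
Reactants: 1 2-bromo-1,3-dimethoxybenzene
Product: 3 4-bromo-3,5-dimethoxyphenol, via arylboronate 2 (not isolated)
Conditions: [Ir(OMe)(cod)]2 (cat.), dtbpy (cat.), B2pin2 (0.6 equiv), THF, 80 °C; then KHSO5 (Oxone), acetone/H2O, rt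
Reagents that add atoms: potassium peroxymonosulfate (active oxidant of Oxone), [K+].[O-]S(=O)(=O)OO
Why: Sterically controlled iridium-catalysed C–H borylation should touch only C5, the one C–H without an ortho substituent, and oxidation of the boronate in the same pot (borylation/oxidation sequence) should give the phenol with the C–Br bond intact.

Step 2
Reactants: 3 4-bromo-3,5-dimethoxyphenol
Product: 4 2-bromo-1,3-dimethoxy-5-(methoxymethoxy)benzene
Conditions: NaH, MOMCl, THF/DMF, 0 °C to rt
Reagents that add atoms: chloromethyl methyl ether (MOMCl), COCCl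
Why: Williamson-type O-alkylation of the sodium phenoxide installs an acetal that should survive organozinc and palladium chemistry and that masks the acidic O–H.

Step 3
Reactants: 5 3,5-bis(benzyloxy)phenol
Product: 6 1,3-bis(benzyloxy)-5-(methoxymethoxy)benzene
Conditions: NaH, MOMCl, THF/DMF, 0 °C to rt
Reagents that add atoms: chloromethyl methyl ether (MOMCl), COCCl
Why: The same Williamson-type O-alkylation protects the phenol and installs the strongest lithium-coordinating group of the ring for the directed metalation that follows.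

Step 4
Reactants: 6 1,3-bis(benzyloxy)-5-(methoxymethoxy)benzene; 4 2-bromo-1,3-dimethoxy-5-(methoxymethoxy)benzene
Product: 9 2',4'-bis(benzyloxy)-2,6-dimethoxy-4,6'-bis(methoxymethoxy)-1,1'-biphenyl, via aryllithium 7 (not isolated), via arylzinc chloride 8 (not isolated)
Conditions: n-BuLi, TMEDA, THF, −20 to 0 °C; ZnCl2, 0 °C to rt; then 4, Pd2(dba)3 (cat.), RuPhos (cat.), THF/NMP, 70 °C
Reagents that add atoms: none
Why: Directed ortho-metalation should place lithium between the OMOM and a benzyloxy group (MOM coordination outweighs the site between two benzyl ethers), transmetalation to zinc gives a base-free nucleophile not subject to protodeboronation, and Negishi coupling with a bulky dialkylbiarylphosphine is an established way to form tetra-ortho-substituted biaryl bonds.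

Step 5
Reactants: 9 2',4'-bis(benzyloxy)-2,6-dimethoxy-4,6'-bis(methoxymethoxy)-1,1'-biphenyl
Product: 10 4',6'-bis(benzyloxy)-2,6-dimethoxy-[1,1'-biphenyl]-2',4-diol
Conditions: conc. HCl (cat.), MeOH/THF, 50 °C
Reagents that add atoms: none
Why: Acid-catalysed acetal exchange with methanol should remove both MOM groups while benzyl and methyl ethers are inert, and it is done here because the later electron-rich arylsilanes would not tolerate acid.

Step 6
Reactants: 10 4',6'-bis(benzyloxy)-2,6-dimethoxy-[1,1'-biphenyl]-2',4-diol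
Product: 11 4',6'-bis(benzyloxy)-2,6-dimethoxy-[1,1'-biphenyl]-2',4-diyl bis(N-isopropylcarbamate)
Conditions: i-PrNCO, Et3N (cat.), CH2Cl2, rt to 40 °C
Reagents that add atoms: isopropyl isocyanate, CC(C)N=C=O
Why: Base-catalysed addition of both phenols to the isocyanate (carbamoylation) gives N–H carbamates, a strong ortho-directing group that can later be removed by mild base instead of acid.

Step 7
Reactants: 11 4',6'-bis(benzyloxy)-2,6-dimethoxy-[1,1'-biphenyl]-2',4-diyl bis(N-isopropylcarbamate)
Product: 15 4',6'-bis(benzyloxy)-2,6-dimethoxy-3,3'-bis(trimethylsilyl)-[1,1'-biphenyl]-2',4-diyl bis(N-isopropylcarbamate), via bis(N-silyl carbamate) 12 (not isolated), via dilithio species 13 (not isolated), via tetrasilyl compound 14 (not isolated)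
Conditions: TMSOTf, TMEDA, Et2O/THF, 0 °C to rt; n-BuLi (2.4 equiv), TMEDA, −78 °C; TMSCl, −78 °C to rt; aq. NaHCO3/MeOH work-up
Reagents that add atoms: chlorotrimethylsilane (TMSCl), C[Si](C)(C)Cl
Why: After in situ N-silylation the carbamate should direct lithiation at −78 °C to the C–H between itself and the neighbouring alkoxy group on each ring (directed ortho-metalation), a temperature at which benzylic deprotonation and metalation between the two benzyl ethers should be slow, and TMSCl traps the dianion before the labile N–Si bonds are hydrolysed on work-up.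

Step 8
Reactants: 15 4',6'-bis(benzyloxy)-2,6-dimethoxy-3,3'-bis(trimethylsilyl)-[1,1'-biphenyl]-2',4-diyl bis(N-isopropylcarbamate)
Product: 17 4',6'-bis(benzyloxy)-2,6-dimethoxy-3,3'-bis(trimethylsilyl)-[1,1'-biphenyl]-2',4-diyl bis(trifluoromethanesulfonate), via bis(silylphenol) 16 (not isolated)
Conditions: DBU, Et2NH, MeCN, 40 °C; then PhNTf2, rt to 40 °C
Reagents that add atoms: N-phenylbis(trifluoromethanesulfonimide), O=S(=O)(N(c1ccccc1)S(=O)(=O)C(F)(F)F)C(F)(F)F
Why: DBU deprotonates the carbamate N–H so that the phenoxide is expelled (E1cB) while Et2NH traps the isocyanate as a urea, and the ortho-silyl phenoxide is sulfonylated in the same pot (carbamate cleavage/triflation), so the protodesilylation-prone silylphenol is never isolated or exposed to acid.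

Step 9
Reactants: 18 1-(benzyloxy)-4-ethynylbenzene
Product: 20 3-[4-(benzyloxy)phenyl]propiolic acid, via lithium acetylide 19 (not isolated)
Conditions: n-BuLi, THF, −78 °C; CO2, −78 °C to rt; aq. HCl
Reagents that add atoms: carbon dioxide, O=C=O
Why: Deprotonation of the terminal alkyne and carboxylation of the lithium acetylide is the standard route to arylpropiolic acids, and the acetylenic C–H is far more acidic than the benzylic ether position.

Step 10
Reactants: 17 4',6'-bis(benzyloxy)-2,6-dimethoxy-3,3'-bis(trimethylsilyl)-[1,1'-biphenyl]-2',4-diyl bis(trifluoromethanesulfonate); 20 3-[4-(benzyloxy)phenyl]propiolic acid (two molecules, used in excess)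
Product: 22 5,7-bis(benzyloxy)-2-[4-(benzyloxy)phenyl]-8-{2-[4-(benzyloxy)phenyl]-5,7-dimethoxy-4-oxo-4H-chromen-6-yl}-4H-chromen-4-one, via bis(hydroxyaryl ynone) 21 (not isolated)
Conditions: 20 (3 equiv), CsF (8 equiv), THF, 125 °C, sealed tube
Reagents that add atoms: none
Why: Fluoride removes each trimethylsilyl group with loss of triflate to give, one after the other, the C4a–C8a aryne of each ring A; the caesium carboxylate of 20 adds through oxygen to C8a, the aryl anion left at C4a attacks the adjacent ester carbonyl to form a four-membered alkoxide, and its ring-opening moves the acyl group to C4a and frees the C8a phenoxide of a 2-hydroxyaryl ynone. The closest known reaction type is the insertion of arynes from 2-silylaryl triflates into the C–O bond of carboxylic acids under CsF in hot THF, which with arylpropiolic acids is known to run on to flavones. Each pyranone ring then closes by 6-endo-dig oxa-Michael addition of the C8a phenoxide to the alkyne carbon bearing the aryl group (O1–C2), and the resulting vinyl anion is protonated at C3 by further acid. No stereocentre is formed. The selectivity needed is regiochemical: in both arynes the alkoxy group on C5 polarises the triple bond so that the nucleophile enters at the remote carbon C8a and the negative charge develops at C4a next to the inductively withdrawing oxygen, which is exactly the 5-oxygenated flavone pattern. In the 8-linked ring this electronic bias has to outweigh the steric shielding of C8a by the neighbouring biaryl bond, which the small carboxylate oxygen and the weak directing effect of an aryl substituent should allow.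

Step 11
Reactants: 22 5,7-bis(benzyloxy)-2-[4-(benzyloxy)phenyl]-8-{2-[4-(benzyloxy)phenyl]-5,7-dimethoxy-4-oxo-4H-chromen-6-yl}-4H-chromen-4-one
Product: 23 5,7-dihydroxy-8-[5-hydroxy-2-(4-hydroxyphenyl)-7-methoxy-4-oxo-4H-chromen-6-yl]-2-(4-hydroxyphenyl)-4H-chromen-4-one (target)
Conditions: BCl3, C6HMe5, CH2Cl2, −78 °C to 0 °C then rt; MeOH/H2O quench
Reagents that add atoms: none
Why: BCl3 with pentamethylbenzene as a non-basic benzyl-cation scavenger cleaves the four aryl benzyl ethers at low temperature, and on warming the BCl3 chelated between the C4 carbonyl and O-5 of the 6-linked unit should demethylate only that peri methoxy group, leaving the non-chelated 7-methoxy group (Lewis-acid ether cleavage with chelation-controlled demethylation).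

Compound list
1 | 2-bromo-1,3-dimethoxybenzene | COc1cccc(OC)c1Br | starting material
2 | 2-(4-bromo-3,5-dimethoxyphenyl)-4,4,5,5-tetramethyl-1,3,2-dioxaborolane | COc1cc(B2OC(C)(C)C(C)(C)O2)cc(OC)c1Br | intermediate (not isolated)
3 | 4-bromo-3,5-dimethoxyphenol | COc1cc(O)cc(OC)c1Br | intermediate
4 | 2-bromo-1,3-dimethoxy-5-(methoxymethoxy)benzene | COCOc1cc(OC)c(Br)c(OC)c1 | intermediate
5 | 3,5-bis(benzyloxy)phenol | Oc1cc(OCc2ccccc2)cc(OCc2ccccc2)c1 | starting material
6 | 1,3-bis(benzyloxy)-5-(methoxymethoxy)benzene | COCOc1cc(OCc2ccccc2)cc(OCc2ccccc2)c1 | intermediate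
7 | [2,4-bis(benzyloxy)-6-(methoxymethoxy)phenyl]lithium | [Li]c1c(OCOC)cc(OCc2ccccc2)cc1OCc1ccccc1 | intermediate (not isolated)
8 | chloro[2,4-bis(benzyloxy)-6-(methoxymethoxy)phenyl]zinc | Cl[Zn]c1c(OCOC)cc(OCc2ccccc2)cc1OCc1ccccc1 | intermediate (not isolated)
9 | 2',4'-bis(benzyloxy)-2,6-dimethoxy-4,6'-bis(methoxymethoxy)-1,1'-biphenyl | COCOc1cc(OC)c(-c2c(OCOC)cc(OCc3ccccc3)cc2OCc2ccccc2)c(OC)c1 | intermediate
10 | 4',6'-bis(benzyloxy)-2,6-dimethoxy-[1,1'-biphenyl]-2',4-diol | COc1cc(O)cc(OC)c1-c1c(O)cc(OCc2ccccc2)cc1OCc1ccccc1 | intermediate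
11 | 4',6'-bis(benzyloxy)-2,6-dimethoxy-[1,1'-biphenyl]-2',4-diyl bis(N-isopropylcarbamate) | COc1cc(OC(=O)NC(C)C)cc(OC)c1-c1c(OC(=O)NC(C)C)cc(OCc2ccccc2)cc1OCc1ccccc1 | intermediate
12 | 4',6'-bis(benzyloxy)-2,6-dimethoxy-[1,1'-biphenyl]-2',4-diyl bis[N-isopropyl-N-(trimethylsilyl)carbamate] | COc1cc(OC(=O)N(C(C)C)[Si](C)(C)C)cc(OC)c1-c1c(OC(=O)N(C(C)C)[Si](C)(C)C)cc(OCc2ccccc2)cc1OCc1ccccc1 | intermediate (not isolated)
13 | 3,3'-dilithio derivative of 12 (lithium between the carbamate oxygen and the flanking alkoxy group on each ring) | COc1cc(OC(=O)N(C(C)C)[Si](C)(C)C)c([Li])c(OC)c1-c1c(OC(=O)N(C(C)C)[Si](C)(C)C)c([Li])c(OCc2ccccc2)cc1OCc1ccccc1 | intermediate (not isolated)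
14 | 3,3'-bis(trimethylsilyl) derivative of 12 | COc1cc(OC(=O)N(C(C)C)[Si](C)(C)C)c([Si](C)(C)C)c(OC)c1-c1c(OC(=O)N(C(C)C)[Si](C)(C)C)c([Si](C)(C)C)c(OCc2ccccc2)cc1OCc1ccccc1 | intermediate (not isolated)
15 | 4',6'-bis(benzyloxy)-2,6-dimethoxy-3,3'-bis(trimethylsilyl)-[1,1'-biphenyl]-2',4-diyl bis(N-isopropylcarbamate) | COc1cc(OC(=O)NC(C)C)c([Si](C)(C)C)c(OC)c1-c1c(OC(=O)NC(C)C)c([Si](C)(C)C)c(OCc2ccccc2)cc1OCc1ccccc1 | intermediate
16 | 4',6'-bis(benzyloxy)-2,6-dimethoxy-3,3'-bis(trimethylsilyl)-[1,1'-biphenyl]-2',4-diol (formed as its phenoxide) | COc1cc(O)c([Si](C)(C)C)c(OC)c1-c1c(O)c([Si](C)(C)C)c(OCc2ccccc2)cc1OCc1ccccc1 | intermediate (not isolated)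
17 | 4',6'-bis(benzyloxy)-2,6-dimethoxy-3,3'-bis(trimethylsilyl)-[1,1'-biphenyl]-2',4-diyl bis(trifluoromethanesulfonate) | COc1cc(OS(=O)(=O)C(F)(F)F)c([Si](C)(C)C)c(OC)c1-c1c(OCc2ccccc2)cc(OCc2ccccc2)c([Si](C)(C)C)c1OS(=O)(=O)C(F)(F)F | intermediate
18 | 1-(benzyloxy)-4-ethynylbenzene | C#Cc1ccc(OCc2ccccc2)cc1 | starting material
19 | lithium [4-(benzyloxy)phenyl]acetylide | [Li]C#Cc1ccc(OCc2ccccc2)cc1 | intermediate (not isolated)
20 | 3-[4-(benzyloxy)phenyl]propiolic acid | OC(=O)C#Cc1ccc(OCc2ccccc2)cc1 | intermediate
21 | 1,1'-[4',6'-bis(benzyloxy)-2',4-dihydroxy-2,6-dimethoxy-[1,1'-biphenyl]-3,3'-diyl]bis{3-[4-(benzyloxy)phenyl]prop-2-yn-1-one} (formed as its bis-phenoxide) | COc1cc(O)c(C(=O)C#Cc2ccc(OCc3ccccc3)cc2)c(OC)c1-c1c(OCc2ccccc2)cc(OCc2ccccc2)c(C(=O)C#Cc2ccc(OCc3ccccc3)cc2)c1O | intermediate (not isolated)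
22 | 5,7-bis(benzyloxy)-2-[4-(benzyloxy)phenyl]-8-{2-[4-(benzyloxy)phenyl]-5,7-dimethoxy-4-oxo-4H-chromen-6-yl}-4H-chromen-4-one | COc1cc2oc(-c3ccc(OCc4ccccc4)cc3)cc(=O)c2c(OC)c1-c1c(OCc2ccccc2)cc(OCc2ccccc2)c2c(=O)cc(-c3ccc(OCc4ccccc4)cc3)oc12 | intermediate
23 | 5,7-dihydroxy-8-[5-hydroxy-2-(4-hydroxyphenyl)-7-methoxy-4-oxo-4H-chromen-6-yl]-2-(4-hydroxyphenyl)-4H-chromen-4-one (6,8''-biapigenin 7-O-methyl ether) | COc1cc2oc(-c3ccc(O)cc3)cc(=O)c2c(O)c1-c1c(O)cc(O)c2c(=O)cc(-c3ccc(O)cc3)oc12 | target

Total step count: 11. Longest linear sequence: 9 steps (steps 1, 2, 4, 5, 6, 7, 8, 10, 11).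

Steps most likely to fail

Step 10. The propiolic acid may decarboxylate at the reaction temperature before it is captured. The aryl anion at C4a may be protonated before acyl transfer, which stops at an O-aryl ester. The carboxylate may add at C4a of the aryne of the 8-linked ring, where the biaryl bond crowds C8a. Only one of the two silyl triflate units may be converted. Fallback by classical flavone construction, setting out from 11: the N-silylation and ortho-lithiation of step 7 are repeated (through 12 and 13), and 13 is quenched with N-methoxy-N-methylacetamide instead of TMSCl to give, after work-up, the bis(ortho-acetyl) bis-carbamate F1. KOH in EtOH with 4-(benzyloxy)benzaldehyde cleaves both carbamates and brings about Claisen–Schmidt condensation to the bis(2'-hydroxychalcone) F2. Oxidative cyclisation with catalytic iodine in DMSO at 130 °C closes both pyranone rings and rejoins the route at 22.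

Step 4. Transmetalation and reductive elimination at two doubly ortho-substituted carbons may be slow, so that protodezincation and homocoupling take over. Part of the metalation may also occur between the two benzyl ethers. Fallback that avoids cross-coupling, setting out from 6: aryllithium 7 is added at −78 °C to 2,6-dimethoxy-1,4-benzoquinone, where 1,2-addition should take place at the carbonyl flanked by the two methoxy-bearing carbons, the other carbonyl being deactivated as a doubly vinylogous ester. This gives the quinol F3. Reductive aromatisation with Zn in AcOH gives the mono-MOM biaryl phenol F4, and the acid methanolysis of step 5 removes the remaining MOM group and rejoins the route at 10.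

Step 7. Benzylic deprotonation of the benzyl ethers (with subsequent Wittig-type rearrangement or C-silylation) may compete. Metalation may occur between the two benzyloxy groups, or the second lithiation at the crowded bis(benzyloxy) ring may stay incomplete. Fallback through halogen–lithium exchange, setting out from 10: amine-mediated ortho-bromination (NBS, catalytic i-Pr2NH, CH2Cl2, −78 to 0 °C) should give the 3,3'-dibromo diol F5, the para position of the benzyloxy ring being shielded by its two benzyl ethers. Heating with HMDS gives the bis(trimethylsilyl ether) F6. n-BuLi in THF at −100 °C effects bromine–lithium exchange, which is faster than any deprotonation, followed by 1,3-migration of silicon from oxygen to carbon (retro-Brook) to give the lithium phenoxide of 16. Quenching with Tf2O in the same flask rejoins the route at 17.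

Further compounds
F1 | step 10 | 3,3'-diacetyl-4',6'-bis(benzyloxy)-2,6-dimethoxy-[1,1'-biphenyl]-2',4-diyl bis(N-isopropylcarbamate) | COc1cc(OC(=O)NC(C)C)c(C(C)=O)c(OC)c1-c1c(OC(=O)NC(C)C)c(C(C)=O)c(OCc2ccccc2)cc1OCc1ccccc1
F2 | step 10 | (2E,2'E)-1,1'-[4',6'-bis(benzyloxy)-2',4-dihydroxy-2,6-dimethoxy-[1,1'-biphenyl]-3,3'-diyl]bis{3-[4-(benzyloxy)phenyl]prop-2-en-1-one} | COc1cc(O)c(C(=O)/C=C/c2ccc(OCc3ccccc3)cc2)c(OC)c1-c1c(O)c(C(=O)/C=C/c2ccc(OCc3ccccc3)cc2)c(OCc2ccccc2)cc1OCc1ccccc1
F3 | step 4 | 4-[2,4-bis(benzyloxy)-6-(methoxymethoxy)phenyl]-4-hydroxy-3,5-dimethoxycyclohexa-2,5-dien-1-one | COC1=CC(=O)C=C(OC)C1(O)c1c(OCOC)cc(OCc2ccccc2)cc1OCc1ccccc1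
F4 | step 4 | 2',4'-bis(benzyloxy)-2,6-dimethoxy-6'-(methoxymethoxy)-[1,1'-biphenyl]-4-ol | COc1cc(O)cc(OC)c1-c1c(OCOC)cc(OCc2ccccc2)cc1OCc1ccccc1
F5 | step 7 | 4',6'-bis(benzyloxy)-3,3'-dibromo-2,6-dimethoxy-[1,1'-biphenyl]-2',4-diol | COc1cc(O)c(Br)c(OC)c1-c1c(O)c(Br)c(OCc2ccccc2)cc1OCc1ccccc1
F6 | step 7 | {[4',6'-bis(benzyloxy)-3,3'-dibromo-2,6-dimethoxy-[1,1'-biphenyl]-2',4-diyl]bis(oxy)}bis(trimethylsilane) | COc1cc(O[Si](C)(C)C)c(Br)c(OC)c1-c1c(O[Si](C)(C)C)c(Br)c(OCc2ccccc2)cc1OCc1ccccc1
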